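**Plan**
- Retrosynthesis: after removal of two acetates, the only skeletal cuts are the two aryl–CH2 bonds, C8–C1'' on ring A and C5'–C1''' on ring B.
- Enabling feature: C8 is ortho to O7 and C5' is ortho to O4'. These are the two hydroxyls conjugated with the C4 carbonyl and the most acidic of the core, so each C-prenyl group is a masked O-(1,1-dimethylallyl) group. One double aromatic Claisen rearrangement moves both to carbon.
- Further back, the O7 and O4' ether bonds are cut to 3-chloro-3-methylbut-1-yne and the O3–CH3 bond to iodomethane. The flavonol comes from rutin, whose sugar marks O3.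
- Forward order: no ring is built, since rings A, C and B come intact from rutin. O3 is methylated, O7/O4' are alkylated, O5/O3' are acetylated, the alkynes are semi-reduced, both side chains are moved from O to C, and the acetates are removed.
- Stereochemistry: the target has no stereocentre and no stereogenic double bond, so nothing has to be controlled. The sugar stereocentres of rutin are discarded in step 1.

Key step: step 7

Remark: the target is achiral, so "single enantiomer" is read as the single constitutional isomer; rutin is chosen over quercetin as the source of the core because its glycoside differentiates O3 from O7/O4' from the outset.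

**Step 1**
Reactants: 1 rutin
Product: 3 quercetin 7,3',4'-tribenzyl ether, via rutin 7,3',4'-tribenzyl ether 2 (not isolated)
Conditions: BnBr (3.3 equiv), K2CO3, DMF, 60 °C; filter, concentrate; then 2 M HCl (aq)/EtOH, reflux
Reagents that add atoms: benzyl bromide, BrCc1ccccc1
Why: Williamson benzylation should take the three non-chelated phenols (O7, O4', O3') while the rutinoside blocks O3 and the O5–H···O=C4 hydrogen bond keeps O5 inert, and the following acid-catalysed glycoside hydrolysis, to which aryl benzyl ethers are stable, uncovers only the 3-OH.

**Step 2**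
Reactants: 3 quercetin 7,3',4'-tribenzyl ether; 4 iodomethane
Product: 5 quercetin 3-methyl ether 7,3',4'-tribenzyl ether
Conditions: MeI (1.2 equiv), K2CO3, DMF, rt
Reagents that add atoms: iodomethane, CI
Why: Williamson O-methylation should occur only at the enolic 3-OH, the one hydroxyl left that is not locked in the chelate with the C4 carbonyl.

**Step 3**
Reactants: 5 quercetin 3-methyl ether 7,3',4'-tribenzyl ether
Product: 6 quercetin 3-methyl ether (3-O-methylquercetin)
Conditions: H2 (1 atm), 10% Pd/C, THF–MeOH, rt
Reagents that add atoms: none
Why: catalytic hydrogenolysis cleaves the three benzyl ethers, and the tetrasubstituted, conjugated C2=C3 bond of the flavone is not expected to be reduced under these mild conditions.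

**Step 4**
Reactants: 6 quercetin 3-methyl ether; 7 3-chloro-3-methylbut-1-yne
Product: 8 quercetin 3-methyl ether 7,4'-bis(2-methylbut-3-yn-2-yl) ether
Conditions: 7 (2.3 equiv, in portions), K2CO3 (2.2 equiv), KI (cat.), CuI (cat.), acetone, 55 °C, Ar
Reagents that add atoms: 3-chloro-3-methylbut-1-yne, C#CC(C)(C)Cl
Why: copper-assisted propargylic etherification of phenoxides should select O7 and O4', the two hydroxyls conjugated with the C4 carbonyl that the limited base ionises first, while O3' (second ionisation of the catechol) and chelated O5 stay free, in line with the known 7,4'-dialkylation of quercetin 3-O-glycosides.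

**Step 5**
Reactants: 8 quercetin 3-methyl ether 7,4'-bis(2-methylbut-3-yn-2-yl) ether
Product: 9 quercetin 3-methyl ether 7,4'-bis(2-methylbut-3-yn-2-yl) ether 5,3'-diacetate
Conditions: Ac2O, pyridine, DMAP (cat.), rt to 40 °C
Reagents that add atoms: acetic anhydride, CC(=O)OC(C)=O
Why: DMAP-catalysed acetylation caps the 3'-OH and is strong enough to acylate the chelated 5-OH, which removes the hydrogen bond that would later steer the ring-A shift to C6.

**Step 6**
Reactants: 9 quercetin 3-methyl ether 7,4'-bis(2-methylbut-3-yn-2-yl) ether 5,3'-diacetate
Product: 10 quercetin 3-methyl ether 7,4'-bis(2-methylbut-3-en-2-yl) ether 5,3'-diacetate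
Conditions: H2 (1 atm), Lindlar catalyst, quinoline, EtOAc, rt, stopped after 2 equiv H2
Reagents that add atoms: none
Why: Lindlar semi-hydrogenation should stop each terminal alkyne at the vinyl stage without touching the aryl acetates or the flavone, and it runs at room temperature, well below the onset of the sigmatropic shift.

**Step 7**
Reactants: 10 quercetin 3-methyl ether 7,4'-bis(2-methylbut-3-en-2-yl) ether 5,3'-diacetate
Product: 11 8,5'-diprenylquercetin 3-methyl ether 5,3'-diacetate
Conditions: PhNEt2 (degassed), 150–180 °C, Ar
Reagents that add atoms: none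
Why: Each aryl 1,1-dimethylallyl ether should undergo a concerted suprafacial [3,3] shift through a chair-like six-membered transition state in which the vinyl CH2 terminus bonds to the ring carbon ortho to the ether oxygen, so the allyl unit is inverted and arrives as the linear 3-methylbut-2-enyl group, and the ortho-dienone then enolises to return O7–H and O4'–H. This is the thermal aromatic Claisen rearrangement of tertiary allyl aryl ethers to ortho-prenylphenols, a reaction type established on 7-O-alkylated flavonoids and on simple phenols. No ring is closed and no stereocentre is formed (each new alkene carries two identical methyl groups), so only site selectivity matters. On ring B the oxygen O4' has a single free ortho carbon, C5', because C3' carries the acetoxy group and a shift there would give a dienone that cannot enolise and can only revert. On ring A the choice is C8 against C6: with O5 acetylated the O5–H···O=C4 chelate that favours C6 is absent, so the shift should follow the higher C7–C8 double-bond character of the benzopyranone and the lower crowding away from the peri-acetoxy group, and go to C8. The weakly basic amine solvent buffers traces of acid that would ionise the tertiary ethers or close the freed ortho-prenylphenols to dimethylchromans.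

**Step 8**
Reactants: 11 8,5'-diprenylquercetin 3-methyl ether 5,3'-diacetate
Product: 12 5,7,3',4'-tetrahydroxy-3-methoxy-8,5'-diprenylflavone (target)
Conditions: K2CO3 (cat.), degassed MeOH, 0 °C to rt, Ar; aq. NH4Cl
Reagents that add atoms: none
Why: base-catalysed transesterification with methanol removes both aryl acetates under non-acidic conditions that leave the ortho-prenylphenols open, and any O3' to O4' acetyl migration during step 7 is without consequence because both esters fall here.

**Compound list**
1 | rutin, quercetin 3-O-[α-L-rhamnopyranosyl-(1→6)-β-D-glucopyranoside] | C[C@H]1[C@@H]([C@H]([C@H]([C@@H](O1)OC[C@@H]2[C@H]([C@@H]([C@H]([C@@H](O2)Oc3c(-c4ccc(O)c(O)c4)oc4cc(O)cc(O)c4c3=O)O)O)O)O)O)O | starting material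
2 | rutin 7,3',4'-tribenzyl ether | C[C@H]1[C@@H]([C@H]([C@H]([C@@H](O1)OC[C@@H]2[C@H]([C@@H]([C@H]([C@@H](O2)Oc3c(-c4ccc(OCc5ccccc5)c(OCc5ccccc5)c4)oc4cc(OCc5ccccc5)cc(O)c4c3=O)O)O)O)O)O)O | intermediate
3 | quercetin 7,3',4'-tribenzyl ether (3,5-dihydroxy) | O=c1c(O)c(-c2ccc(OCc3ccccc3)c(OCc3ccccc3)c2)oc2cc(OCc3ccccc3)cc(O)c12 | intermediate
4 | iodomethane | CI | starting material
5 | quercetin 3-methyl ether 7,3',4'-tribenzyl ether (5-hydroxy) | COc1c(-c2ccc(OCc3ccccc3)c(OCc3ccccc3)c2)oc2cc(OCc3ccccc3)cc(O)c2c1=O | intermediate
6 | quercetin 3-methyl ether (5,7,3',4'-tetrahydroxy-3-methoxyflavone) | COc1c(-c2ccc(O)c(O)c2)oc2cc(O)cc(O)c2c1=O | intermediate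
7 | 3-chloro-3-methylbut-1-yne | C#CC(C)(C)Cl | starting material
8 | quercetin 3-methyl ether 7,4'-bis(2-methylbut-3-yn-2-yl) ether (5,3'-dihydroxy) | COc1c(-c2ccc(OC(C)(C)C#C)c(O)c2)oc2cc(OC(C)(C)C#C)cc(O)c2c1=O | intermediate
9 | quercetin 3-methyl ether 7,4'-bis(2-methylbut-3-yn-2-yl) ether 5,3'-diacetate | COc1c(-c2ccc(OC(C)(C)C#C)c(OC(C)=O)c2)oc2cc(OC(C)(C)C#C)cc(OC(C)=O)c2c1=O | intermediate
10 | quercetin 3-methyl ether 7,4'-bis(2-methylbut-3-en-2-yl) ether 5,3'-diacetate (Claisen precursor) | COc1c(-c2ccc(OC(C)(C)C=C)c(OC(C)=O)c2)oc2cc(OC(C)(C)C=C)cc(OC(C)=O)c2c1=O | intermediate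
11 | 8,5'-diprenylquercetin 3-methyl ether 5,3'-diacetate (7,4'-dihydroxy; Claisen product) | COc1c(-c2cc(OC(C)=O)c(O)c(CC=C(C)C)c2)oc2c(CC=C(C)C)c(O)cc(OC(C)=O)c2c1=O | intermediate
12 | 5,7,3',4'-tetrahydroxy-3-methoxy-8,5'-diprenylflavone | COc1c(-c2cc(O)c(O)c(CC=C(C)C)c2)oc2c(CC=C(C)C)c(O)cc(O)c2c1=O | target

**Step count**
Total steps: 8. Longest linear sequence: 8 steps (rutin 1 to target 12).

**Steps most likely to fail**

Step 7. The tertiary C–O bonds may ionise or lose isoprene faster than they rearrange, part of the ring-A shift may be diverted to C6, and the freed phenols may add to their own prenyl double bonds. The fallback moves unsubstituted allyl groups, which cannot ionise or extrude a diene, and adds the two methyl groups afterwards by olefin metathesis. It sets out from 6. Allyl bromide and K2CO3 in DMF, with the same site preference as step 4, should give quercetin 3-methyl ether 7,4'-diallyl ether F1. Ac2O, pyridine and DMAP should give its 5,3'-diacetate F2. Heating F2 in PhNEt2 near 200 °C should give 8,5'-diallylquercetin 3-methyl ether 5,3'-diacetate F3, since the allyl Claisen shift of 7-allyloxy-5-acyloxyflavones is known to favour C8. Cross-metathesis of F3 with excess 2-methylbut-2-ene and a second-generation Grubbs catalyst in CH2Cl2 at 40 °C turns both allyl groups into prenyl groups and returns to the route at 11.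

Step 4. Alkylation may spread to O3' or stall after O7, and the tertiary chloride may be consumed by elimination before both ethers are formed. The fallback bases the discrimination on the lability of aryl acetates instead of on partial deprotonation of free phenols. It sets out from 6. Exhaustive acetylation (Ac2O, pyridine, DMAP) should give quercetin 3-methyl ether 5,7,3',4'-tetraacetate F4. Heating F4 with 7, K2CO3 and KI in acetone uses the known alkylative deacetylation of flavonol peracetates, in which the acetates on O7 and then O4' (the best phenoxide leaving groups) are cleaved and the phenoxides etherified in the same flask. This returns directly at 9.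

Step 6. Hydrogen uptake may not stop at the alkene, and the saturated tert-pentyl ethers so formed cannot rearrange and would be hard to separate. The fallback installs the 1,1-dimethylallyl ethers without any hydrogenation. It sets out from 6. Palladium(0)-catalysed O-allylation of Tsuji–Trost type with methyl 2-methylbut-3-en-2-yl carbonate [Pd(PPh3)4, THF, 0 °C] delivers phenols to the tertiary terminus of the dimethylallyl–palladium complex. It should give quercetin 3-methyl ether 7,4'-bis(2-methylbut-3-en-2-yl) ether F5. Acetylation of F5 (Ac2O, pyridine, DMAP, rt) returns to the route at 10.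

**Further compounds**
F1 | step 7 | quercetin 3-methyl ether 7,4'-diallyl ether | COc1c(-c2ccc(OCC=C)c(O)c2)oc2cc(OCC=C)cc(O)c2c1=O
F2 | step 7 | quercetin 3-methyl ether 7,4'-diallyl ether 5,3'-diacetate | COc1c(-c2ccc(OCC=C)c(OC(C)=O)c2)oc2cc(OCC=C)cc(OC(C)=O)c2c1=O
F3 | step 7 | 8,5'-diallylquercetin 3-methyl ether 5,3'-diacetate | COc1c(-c2cc(OC(C)=O)c(O)c(CC=C)c2)oc2c(CC=C)c(O)cc(OC(C)=O)c2c1=O
F4 | step 4 | quercetin 3-methyl ether 5,7,3',4'-tetraacetate | COc1c(-c2ccc(OC(C)=O)c(OC(C)=O)c2)oc2cc(OC(C)=O)cc(OC(C)=O)c2c1=O
F5 | step 6 | quercetin 3-methyl ether 7,4'-bis(2-methylbut-3-en-2-yl) ether | COc1c(-c2ccc(OC(C)(C)C=C)c(O)c2)oc2cc(OC(C)(C)C=C)cc(O)c2c1=O
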